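**Plan**

1. Retrosynthesis: both CO2H groups go back to silyl-protected CH2OH arms. Each pyranone is cut at O1–C2 and C4–C5, which releases a methylmalonyl unit and leaves an acetyl group. The two acetyl carbonyl carbons (pyranone C-6) are then read as the carboxyl carbons of a cis-1,2-dicarboxylic unit, and last the two C–CH3 bonds at the quaternary ring carbons are cut.
2. Enabling feature: the adjacent quaternary cyclobutane carbons C-3 and C-4 each carry a methyl and a pyranone C-6 on opposite faces. Joined through an N-benzyl nitrogen, these two carbons are the ring-fusion α-carbons of a cis-fused 3-azabicyclo[3.2.0]heptane-2,4-dione (cyclobutane fused to a succinimide), whose enolates can be alkylated only on the exo face.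
3. Forward: the four-membered ring is bought as cis,trans,cis-cyclobutanetetracarboxylic dianhydride, so no carbocycle is made. One anhydride becomes the imide and the other the bis-silyl diol (steps 1–3). Both methyls are then introduced (step 4), and the imide is converted via the anhydride into the bis(methyl ketone) (steps 5–6). The two pyranone rings are closed together from the bis(enol silane) with methylmalonyl dichloride and O-methylated (steps 7–9), and the arms are unmasked and oxidised (steps 10–12).
4. Stereochemistry: the cis,trans,cis pattern of the purchased ring fixes all four ring carbons. The obligatory cis ring fusion transfers it to both quaternary centres in step 4. The two CH centres become epimerisable only in steps 11–12, which are run cold and near pH 4.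

Key step: step 4

Assumption: the target is the meso diacid (pyranones cis to each other, both methyls and both carboxyls on the opposite face), so only relative configuration matters; racemic not-isolated intermediates are drawn as one enantiomer, and methylmalonyl dichloride is taken as a purchasable acid chloride.

**Route**

Step 1
Reactants: 1 cis,trans,cis-cyclobutane-1,2,3,4-tetracarboxylic dianhydride; 2 benzylamine
Product: 5 3-benzyl-2,4-dioxo-3-azabicyclo[3.2.0]heptane-6,7-dicarboxylic acid (meso; both carboxyls exo), via amic acid anhydride 3 (not isolated), via imide anhydride 4 (not isolated)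
Conditions: 1 (3 equiv), DMF, 0 °C, slow addition of 2 (1 equiv), then rt; Ac2O, NaOAc (cat.), 80 °C; H2O, 60 °C; acid–base partition
Reagents that add atoms: benzylamine (2), NCc1ccccc1; water, O
Why: Aminolysis of a cyclic anhydride followed by Ac2O/NaOAc cyclodehydration of the amic acid is the standard imide synthesis; keeping the dianhydride in excess favours reaction at one ring only, water then opens the untouched anhydride, and neutral bis-imide, diacid 5 and water-soluble tetraacid should part on acid–base extraction, while the cis ring fusions keep every stereocentre locked.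

Step 2
Reactants: 5 imide diacid
Product: 6 3-benzyl-6,7-bis(hydroxymethyl)-3-azabicyclo[3.2.0]heptane-2,4-dione (meso; both arms exo)
Conditions: BH3·THF (5 equiv), THF, 0 °C to rt; aqueous NH4Cl work-up
Reagents that add atoms: none
Why: Chemoselective borane reduction of carboxylic acids (through acyloxyboranes) runs at 0 °C to rt where an N-alkyl imide is untouched, as in the reduction of N-phthaloyl amino acids to phthalimido alcohols, and the new hydroxymethyl arms lie trans to the imide carbonyls so that no translactonisation is possible.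

Step 3
Reactants: 6 imide diol; 7 tert-butylchlorodiphenylsilane
Product: 8 3-benzyl-6,7-bis[(tert-butyldiphenylsilyloxy)methyl]-3-azabicyclo[3.2.0]heptane-2,4-dione (meso; both arms exo)
Conditions: TBDPSCl (2.4 equiv), imidazole, DMF, rt
Reagents that add atoms: tert-butylchlorodiphenylsilane (7), CC(C)(C)[Si](Cl)(c1ccccc1)c1ccccc1
Why: Standard silylation of primary alcohols (silyl chloride, imidazole, DMF); the tert-butyldiphenylsilyl ether is chosen because it tolerates the amide base, hydroxide, pH 2 acid, MeLi and HCl met later and falls to fluoride without harming a pyranone.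

Step 4
Reactants: 8 bis-silyl imide; 9 iodomethane
Product: 11 3-benzyl-1,5-dimethyl-6,7-bis[(tert-butyldiphenylsilyloxy)methyl]-3-azabicyclo[3.2.0]heptane-2,4-dione (meso; both methyls and both arms exo), via monomethyl imide 10 (not isolated)
Conditions: LiN(iPr)2 (1.1 equiv), THF, −78 °C; MeI (1.2 equiv), to −40 °C; LiN(iPr)2 (1.5 equiv), DMPU, −78 to −40 °C; MeI (3 equiv), to 0 °C
Reagents that add atoms: iodomethane (9), CI
Why: LiN(iPr)2 removes one exo ring-fusion hydrogen α to an imide carbonyl to give a lithium enolate whose C=C lies inside the five-membered ring, iodomethane alkylates it at carbon by SN2, and the sequence is repeated in the same flask at the second ring-fusion carbon through monomethyl imide 10. The closest known reaction type is the ring-fusion alkylation of enolates of cis-fused bicyclic succinimides and of cyclobutanecarboxylate enolates. No ring is closed, so no mode of closure arises. Each new quaternary stereocentre is controlled by the bicyclic skeleton: a trans-fused 3-azabicyclo[3.2.0]heptane is out of reach, so the electrophile must take the exo position that the hydrogen left and the carbonyl stays on its face, which sets both methyls cis to each other and cis to the silyloxymethyl arms as the target demands. The step needs site selectivity and C- over O-alkylation: with C-6 and C-7 carrying only CH2OSi groups there is no other C–H acid in the molecule, no epimerisable centre and no carbonyl that could trigger a retro-Michael scission of the four-membered ring, and the soft electrophile favours carbon. Because the second deprotonation has a quaternary neighbour it will be the sluggish one, hence the excess base, DMPU and higher temperature.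

Step 5
Reactants: 11 dimethylated imide
Product: 13 1,5-dimethyl-6,7-bis[(tert-butyldiphenylsilyloxy)methyl]-3-oxabicyclo[3.2.0]heptane-2,4-dione (meso cyclic anhydride; methyls and arms exo), via amic acid 12 (not isolated)
Conditions: LiOH (3 equiv), THF/H2O, 40 °C; 1 M HCl to pH 2, 60 °C; toluene azeotrope
Reagents that add atoms: lithium hydroxide, [Li+].[OH-]
Why: Imide hydrolysis by hydroxide gives the amate, and after acidification the carboxylic acid held syn to the amide on the tetrasubstituted ring expels benzylamine to form the five-membered anhydride (carboxyl-assisted amide cleavage known for maleamic and tetraalkylsuccinamic acids); any open diacid should reclose on azeotropic drying and would in any case feed step 6 equally well.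

Step 6
Reactants: 13 cyclic anhydride; 15 methyllithium
Product: 17 cis-1,2-diacetyl-1,2-dimethyl-3,4-bis[(tert-butyldiphenylsilyloxy)methyl]cyclobutane (meso; acetyls on one face; methyls and arms on the other), via dilithium dicarboxylate 14 (not isolated), via tetralithium bis-diolate 16 (not isolated)
Conditions: LiOH·H2O (2.0 equiv), THF/H2O, rt, evaporate and dry (toluene azeotrope); MeLi (8 equiv), THF/Et2O, 0 °C to rt; inverse quench into cold 1 M HCl
Reagents that add atoms: methyllithium (15), [Li]C
Why: Ketone synthesis from a lithium carboxylate and an alkyllithium: each carboxylate adds one MeLi to a geminal dilithium diolate that cannot collapse before protonation, so over-addition is avoided by inverse quench into acid; tertiary (α-quaternary) carboxylates are proven substrates and here both sit on the ring face that otherwise bears only hydrogen.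

Step 7
Reactants: 17 diketone; 18 trimethylsilyl trifluoromethanesulfonate
Product: 19 bis(trimethylsilyl enol ether) of 17 (meso; two 1-(trimethylsilyloxy)vinyl groups in place of the acetyls)
Conditions: TMSOTf (2.6 equiv), Et3N (4 equiv), CH2Cl2, 0 °C; pentane/cold NaHCO3 work-up, used crude
Reagents that add atoms: trimethylsilyl trifluoromethanesulfonate (18), C[Si](C)(C)OS(=O)(=O)C(F)(F)F
Why: Silyl enol ether formation by soft enolisation with TMSOTf and Et3N can go only towards the acetyl methyl groups because the other α-carbon is quaternary, and the aldol closure between the two arms would be a Baldwin-disfavoured 5-(enolendo)-exo-trig process.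

Step 8
Reactants: 19 bis(enol silane); 20 methylmalonyl dichloride
Product: 21 cis-1,2-bis(4-hydroxy-3-methyl-2-oxo-2H-pyran-6-yl)-1,2-dimethyl-3,4-bis[(tert-butyldiphenylsilyloxy)methyl]cyclobutane (meso; pyranones on one face; methyls and arms on the other)
Conditions: methylmalonyl dichloride (2.5 equiv), Et2O, −78 °C to rt; volatiles removed in vacuo
Reagents that add atoms: methylmalonyl dichloride (20), CC(C(=O)Cl)C(=O)Cl
Why: Annulation of trimethylsilyl enol ethers with malonyl dichlorides to 4-hydroxy-2-pyranones: C-acylation at the enol CH2 with loss of chlorotrimethylsilane gives a 3,5-dioxoacyl chloride whose enol oxygen lactonises (6-exo-trig acyl substitution) with loss of HCl, which places the reagent's methyl group at pyranone C-3 and the cyclobutane carbon at C-6.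

Step 9
Reactants: 21 bis(hydroxypyranone); 22 dimethyl sulfate
Product: 23 cis-1,2-bis(4-methoxy-3-methyl-2-oxo-2H-pyran-6-yl)-1,2-dimethyl-3,4-bis[(tert-butyldiphenylsilyloxy)methyl]cyclobutane (meso)
Conditions: Me2SO4 (3 equiv), K2CO3, acetone, 50 °C
Reagents that add atoms: dimethyl sulfate (22), COS(=O)(=O)OC
Why: O-Alkylation of the vinylogous acid (Williamson-type) with dimethyl sulfate and K2CO3 in acetone is the usual route from 4-hydroxy-2-pyranones to 4-methoxy-2-pyranones and favours this regioisomer over the 2-methoxy-4-pyranone.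

Step 10
Reactants: 23 bis-silyl ether
Product: 24 cis-3,4-bis(hydroxymethyl)-1,2-bis(4-methoxy-3-methyl-2-oxo-2H-pyran-6-yl)-1,2-dimethylcyclobutane (meso; hydroxymethyls cis to the ring methyls)
Conditions: HF·pyridine, pyridine/THF, 0 °C to rt
Reagents that add atoms: none
Why: Fluoride-induced cleavage of silyl ethers; HF·pyridine is only weakly basic, so the two lactone rings and the methyl vinylogous esters should be left alone.

Step 11
Reactants: 24 diol
Product: 25 cis-3,4-bis(4-methoxy-5-methyl-6-oxo-6H-pyran-2-yl)-3,4-dimethylcyclobutane-1,2-dicarbaldehyde (meso; formyls cis to the ring methyls)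
Conditions: (COCl)2, DMSO, CH2Cl2, −78 °C; iPr2NEt, −78 to −30 °C; cold pH 7 work-up, used at once
Reagents that add atoms: none
Why: Swern oxidation activates both hydroxyls as alkoxysulfonium ions before the base is added, so that no hydroxy aldehyde can close to a lactol (the usual fate of a cis-1,4-diol with other oxidants), and a hindered amine at low temperature should keep the two new α-CH centres from epimerising.

Step 12
Reactants: 25 dialdehyde
Product: 26 CNP0574758.1, cis-3,4-bis(4-methoxy-5-methyl-6-oxo-6H-pyran-2-yl)-3,4-dimethylcyclobutane-1,2-dicarboxylic acid (meso; carboxyls cis to the ring methyls and trans to the pyranones)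
Conditions: NaClO2, NaH2PO4, 2-methyl-2-butene, t-BuOH/H2O, 0 °C to rt
Reagents that add atoms: sodium chlorite, [Na+].[O-]Cl=O
Why: Pinnick oxidation (NaClO2 near pH 4 with 2-methyl-2-butene as hypochlorite scavenger) converts aldehydes into acids without touching the α-stereocentres or chlorinating the pyranone rings, and the cis relationship of the two carboxyls is the one carried from the purchased ring.

**Compound list**

1 | cis,trans,cis-cyclobutane-1,2,3,4-tetracarboxylic 1,2:3,4-dianhydride | O=C1OC(=O)[C@H]2[C@H]3[C@H](C(=O)OC3=O)[C@H]21 | starting material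
2 | benzylamine | NCc1ccccc1 | starting material
3 | mono-benzylamic acid of 1 (one anhydride opened to CONHBn and CO2H, the other intact; racemic) | O=C(NCc1ccccc1)[C@H]1[C@H]2[C@H](C(=O)OC2=O)[C@H]1C(=O)O | intermediate
4 | N-benzylimide anhydride (imide and anhydride rings on opposite faces of the cyclobutane) | O=C1N(Cc2ccccc2)C(=O)[C@H]2[C@H]3[C@H](C(=O)OC3=O)[C@H]21 | intermediate
5 | 3-benzyl-2,4-dioxo-3-azabicyclo[3.2.0]heptane-6,7-dicarboxylic acid (meso; carboxyls exo) | O=C1N(Cc2ccccc2)C(=O)[C@H]2[C@H](C(=O)O)[C@H](C(=O)O)[C@H]21 | intermediate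
6 | 3-benzyl-6,7-bis(hydroxymethyl)-3-azabicyclo[3.2.0]heptane-2,4-dione (meso; arms exo) | O=C1N(Cc2ccccc2)C(=O)[C@H]2[C@H](CO)[C@H](CO)[C@H]21 | intermediate
7 | tert-butylchlorodiphenylsilane | CC(C)(C)[Si](Cl)(c1ccccc1)c1ccccc1 | starting material
8 | 3-benzyl-6,7-bis[(tert-butyldiphenylsilyloxy)methyl]-3-azabicyclo[3.2.0]heptane-2,4-dione (meso; arms exo) | O=C1N(Cc2ccccc2)C(=O)[C@H]2[C@H](CO[Si](c3ccccc3)(c3ccccc3)C(C)(C)C)[C@H](CO[Si](c3ccccc3)(c3ccccc3)C(C)(C)C)[C@H]21 | intermediate
9 | iodomethane | CI | starting material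
10 | 1-methyl derivative of 8 (methyl exo; racemic) | O=C1N(Cc2ccccc2)C(=O)[C@@]2(C)[C@H](CO[Si](c3ccccc3)(c3ccccc3)C(C)(C)C)[C@H](CO[Si](c3ccccc3)(c3ccccc3)C(C)(C)C)[C@H]21 | intermediate
11 | 3-benzyl-1,5-dimethyl-6,7-bis[(tert-butyldiphenylsilyloxy)methyl]-3-azabicyclo[3.2.0]heptane-2,4-dione (meso; methyls and arms exo) | O=C1N(Cc2ccccc2)C(=O)[C@@]2(C)[C@H](CO[Si](c3ccccc3)(c3ccccc3)C(C)(C)C)[C@H](CO[Si](c3ccccc3)(c3ccccc3)C(C)(C)C)[C@]21C | intermediate
12 | cis-2-(benzylcarbamoyl)-1,2-dimethyl-3,4-bis[(tert-butyldiphenylsilyloxy)methyl]cyclobutane-1-carboxylic acid (amic acid, formed as its lithium salt; racemic) | O=C(NCc1ccccc1)[C@@]1(C)[C@H](CO[Si](c2ccccc2)(c2ccccc2)C(C)(C)C)[C@H](CO[Si](c2ccccc2)(c2ccccc2)C(C)(C)C)[C@@]1(C)C(=O)O | intermediate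
13 | 1,5-dimethyl-6,7-bis[(tert-butyldiphenylsilyloxy)methyl]-3-oxabicyclo[3.2.0]heptane-2,4-dione (meso; methyls and arms exo) | O=C1OC(=O)[C@@]2(C)[C@H](CO[Si](c3ccccc3)(c3ccccc3)C(C)(C)C)[C@H](CO[Si](c3ccccc3)(c3ccccc3)C(C)(C)C)[C@]21C | intermediate
14 | dilithium cis-1,2-dimethyl-3,4-bis[(tert-butyldiphenylsilyloxy)methyl]cyclobutane-1,2-dicarboxylate | [Li+].[Li+].[O-]C(=O)[C@@]1(C)[C@H](CO[Si](c2ccccc2)(c2ccccc2)C(C)(C)C)[C@H](CO[Si](c2ccccc2)(c2ccccc2)C(C)(C)C)[C@@]1(C)C([O-])=O | intermediate
15 | methyllithium | [Li]C | starting material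
16 | tetralithium bis(geminal diolate) from addition of MeLi to both carboxylates of 14 | [Li+].[Li+].[Li+].[Li+].CC([O-])([O-])[C@@]1(C)[C@H](CO[Si](c2ccccc2)(c2ccccc2)C(C)(C)C)[C@H](CO[Si](c2ccccc2)(c2ccccc2)C(C)(C)C)[C@@]1(C)C(C)([O-])[O-] | intermediate
17 | cis-1,2-diacetyl-1,2-dimethyl-3,4-bis[(tert-butyldiphenylsilyloxy)methyl]cyclobutane (meso) | CC(=O)[C@@]1(C)[C@H](CO[Si](c2ccccc2)(c2ccccc2)C(C)(C)C)[C@H](CO[Si](c2ccccc2)(c2ccccc2)C(C)(C)C)[C@@]1(C)C(C)=O | intermediate
18 | trimethylsilyl trifluoromethanesulfonate | C[Si](C)(C)OS(=O)(=O)C(F)(F)F | starting material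
19 | bis(trimethylsilyl enol ether) of 17 (meso) | C=C(O[Si](C)(C)C)[C@@]1(C)[C@H](CO[Si](c2ccccc2)(c2ccccc2)C(C)(C)C)[C@H](CO[Si](c2ccccc2)(c2ccccc2)C(C)(C)C)[C@@]1(C)C(=C)O[Si](C)(C)C | intermediate
20 | methylmalonyl dichloride (2-methylpropanedioyl dichloride) | CC(C(=O)Cl)C(=O)Cl | starting material
21 | cis-1,2-bis(4-hydroxy-3-methyl-2-oxo-2H-pyran-6-yl)-1,2-dimethyl-3,4-bis[(tert-butyldiphenylsilyloxy)methyl]cyclobutane (meso) | Oc1cc([C@@]2(C)[C@H](CO[Si](c3ccccc3)(c3ccccc3)C(C)(C)C)[C@H](CO[Si](c3ccccc3)(c3ccccc3)C(C)(C)C)[C@@]2(C)c2cc(O)c(C)c(=O)o2)oc(=O)c1C | intermediate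
22 | dimethyl sulfate | COS(=O)(=O)OC | starting material
23 | cis-1,2-bis(4-methoxy-3-methyl-2-oxo-2H-pyran-6-yl)-1,2-dimethyl-3,4-bis[(tert-butyldiphenylsilyloxy)methyl]cyclobutane (meso) | COc1cc([C@@]2(C)[C@H](CO[Si](c3ccccc3)(c3ccccc3)C(C)(C)C)[C@H](CO[Si](c3ccccc3)(c3ccccc3)C(C)(C)C)[C@@]2(C)c2cc(OC)c(C)c(=O)o2)oc(=O)c1C | intermediate
24 | cis-3,4-bis(hydroxymethyl)-1,2-bis(4-methoxy-3-methyl-2-oxo-2H-pyran-6-yl)-1,2-dimethylcyclobutane (meso) | COc1cc([C@@]2(C)[C@H](CO)[C@H](CO)[C@@]2(C)c2cc(OC)c(C)c(=O)o2)oc(=O)c1C | intermediate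
25 | cis-3,4-bis(4-methoxy-5-methyl-6-oxo-6H-pyran-2-yl)-3,4-dimethylcyclobutane-1,2-dicarbaldehyde (meso) | COc1cc([C@@]2(C)[C@H](C=O)[C@H](C=O)[C@@]2(C)c2cc(OC)c(C)c(=O)o2)oc(=O)c1C | intermediate
26 | CNP0574758.1, cis-3,4-bis(4-methoxy-5-methyl-6-oxo-6H-pyran-2-yl)-3,4-dimethylcyclobutane-1,2-dicarboxylic acid (meso) | COc1cc([C@@]2(C)[C@H](C(=O)O)[C@H](C(=O)O)[C@@]2(C)c2cc(OC)c(C)c(=O)o2)oc(=O)c1C | target

**Totals and weak points**

Total step count: 12. Longest linear sequence: 12 steps (1 to 26).

Steps most likely to fail: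

1. Step 6. The second carboxylate may add MeLi only sluggishly once the molecule is already a polyanion, and a diolate that collapses during the quench would be over-alkylated to a tertiary alcohol. Fallback, setting out from anhydride 13 and returning at diketone 17: reduction with LiAlH4 (THF, 0 °C) should give the bis(hydroxymethyl) compound F1. Swern oxidation then gives the dialdehyde F2, which has no α-hydrogen. Excess MeMgBr (THF, 0 °C to rt), which also consumes any lactolate formed after the first addition, gives the bis(1-hydroxyethyl) compound F3 as a mixture of carbinol epimers. A second Swern oxidation delivers 17.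

2. Step 8. The liberated HCl may protodesilylate the enol ethers before they are acylated, and one acid chloride may bridge the two neighbouring enol ethers instead of lactonising. Fallback, setting out from diketone 17 and returning at bis(hydroxypyranone) 21: soft-enolisation C-acylation (MgBr2·OEt2, iPr2NEt, 1-propanoylbenzotriazole, CH2Cl2) should give the bis(1,3-diketone) F4. Double dianion formation with LiN(iPr)2 (5 equiv, THF, −78 to 0 °C) and carboxylation with CO2 at the ethyl CH2 of each arm gives the bis(3,5-dioxo acid) F5. Cyclodehydration with Ac2O at rt closes both 4-hydroxy-2-pyranone rings to 21.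

3. Step 4. The second deprotonation, beside the new quaternary carbon and under two silyloxymethyl arms, may stall and leave monomethyl material that cannot be pushed on. Fallback, setting out from benzylamine 2 and returning at imide 11: condensation of 2 with purchased 2,3-dimethylmaleic anhydride (CC1=C(C)C(=O)OC1=O; AcOH, reflux) gives N-benzyl-2,3-dimethylmaleimide F6. Acetophenone-sensitised [2+2] photocycloaddition (350 nm, MeCN) with purchased 2,2-dimethyl-4,7-dihydro-1,3-dioxepine (CC1(C)OCC=CCO1, in excess) is expected to give mainly the cis-anti-cis acetonide-protected cycloadduct F7, which already carries both quaternary methyls. Aqueous AcOH releases the diol F8, and silylation with 7 (imidazole, DMF) gives 11.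

**Further compounds**

F1 | step 6 | cis-1,2-bis(hydroxymethyl)-1,2-dimethyl-3,4-bis[(tert-butyldiphenylsilyloxy)methyl]cyclobutane (meso) | OC[C@@]1(C)[C@H](CO[Si](c2ccccc2)(c2ccccc2)C(C)(C)C)[C@H](CO[Si](c2ccccc2)(c2ccccc2)C(C)(C)C)[C@@]1(C)CO
F2 | step 6 | cis-1,2-dimethyl-3,4-bis[(tert-butyldiphenylsilyloxy)methyl]cyclobutane-1,2-dicarbaldehyde (meso) | O=C[C@@]1(C)[C@H](CO[Si](c2ccccc2)(c2ccccc2)C(C)(C)C)[C@H](CO[Si](c2ccccc2)(c2ccccc2)C(C)(C)C)[C@@]1(C)C=O
F3 | step 6 | cis-1,2-bis(1-hydroxyethyl)-1,2-dimethyl-3,4-bis[(tert-butyldiphenylsilyloxy)methyl]cyclobutane (carbinol epimers) | CC(O)[C@@]1(C)[C@H](CO[Si](c2ccccc2)(c2ccccc2)C(C)(C)C)[C@H](CO[Si](c2ccccc2)(c2ccccc2)C(C)(C)C)[C@@]1(C)C(C)O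
F4 | step 8 | cis-1,2-bis(3-oxopentanoyl)-1,2-dimethyl-3,4-bis[(tert-butyldiphenylsilyloxy)methyl]cyclobutane | CCC(=O)CC(=O)[C@@]1(C)[C@H](CO[Si](c2ccccc2)(c2ccccc2)C(C)(C)C)[C@H](CO[Si](c2ccccc2)(c2ccccc2)C(C)(C)C)[C@@]1(C)C(=O)CC(=O)CC
F5 | step 8 | bis(3,5-dioxo acid): each arm of F4 carboxylated to a 4-carboxy-3-oxopentanoyl group (methyl epimers) | OC(=O)C(C)C(=O)CC(=O)[C@@]1(C)[C@H](CO[Si](c2ccccc2)(c2ccccc2)C(C)(C)C)[C@H](CO[Si](c2ccccc2)(c2ccccc2)C(C)(C)C)[C@@]1(C)C(=O)CC(=O)C(C)C(=O)O
F6 | step 4 | N-benzyl-2,3-dimethylmaleimide | CC1=C(C)C(=O)N(Cc2ccccc2)C1=O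
F7 | step 4 | cis-anti-cis photoadduct: 1,5-dimethyl N-benzyl cyclobutane-fused succinimide with C-6/C-7 bridged by CH2OC(CH3)2OCH2 (acetonide; meso) | O=C1N(Cc2ccccc2)C(=O)[C@@]3(C)[C@H]4[C@H](COC(C)(C)OC4)[C@]31C
F8 | step 4 | 3-benzyl-6,7-bis(hydroxymethyl)-1,5-dimethyl-3-azabicyclo[3.2.0]heptane-2,4-dione (meso; methyls and arms exo) | O=C1N(Cc2ccccc2)C(=O)[C@@]2(C)[C@H](CO)[C@H](CO)[C@]21C
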